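## Retrosynthetic overview
1. Target 11 ⇒ tertiary vinyl carbinol 10 (SN2' bromination gives the primary C–Br and the Z-alkene) ⇒ acetoxy chloro ketone 9 (vinyl addition) ⇒ chloro ketone 8 (alpha'-acetoxylation).
2. 8 ⇒ cyclopentanone 4. This is the key one-carbon ring expansion: the quaternary ring carbon shifts onto a chlorocarbenoid carbon, which forms the CHCl–CMe2 bond and installs C–Cl.
3. 4 ⇒ cyclopentenol 2. A bromonium-triggered 1,2-methyl shift builds the gem-dimethyl carbon and sets the neopentylic C–Br stereocentre (new method).
4. 2 ⇒ enone 1 by catalytic asymmetric methyl addition, the only source of absolute configuration.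
5. Ring order: the only ring is the five-membered ring of 1. It is enlarged to the cyclohexane in step 3, and no other ring is formed.

Assumption: the one- and two-carbon donors (dimethylzinc, dichloromethane, vinylmagnesium bromide) are entered as reagents that add atoms and carry no compound number. LDA and the Grignard reagent are bought as solutions.

## Route

Step 1
Reactants: 1 2-methylcyclopent-2-en-1-one
Product: 2 (1S)-1,2-dimethylcyclopent-2-en-1-ol
Conditions: ZnMe2 (2 equiv), Ti(OiPr)4 (1.2 equiv), bis(hydroxycamphorsulfonamide) ligand of trans-cyclohexane-1,2-diamine (5 mol %), toluene/hexane, 23 °C; H2O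
Reagents that add atoms: dimethylzinc, C[Zn]C
Why: This is a titanium-mediated catalytic asymmetric 1,2-addition of a dialkylzinc to a ketone, for which 2-substituted cyclic enones are favourable substrates because the alpha-methyl group makes the two flanks of the carbonyl sterically distinct, and the ligand antipode is chosen so that methyl is delivered to the face that gives the (S)-carbinol.

Step 2
Reactants: 2 (1S)-1,2-dimethylcyclopent-2-en-1-ol
Product: 4 (3R)-3-bromo-2,2-dimethylcyclopentan-1-one, via hydroxyl-face bromonium ion 3 (not isolated)
Conditions: NBS (1.05 equiv), Ph3P=S (5 mol %), CH2Cl2/MeNO2 (4:1), −40 °C, dark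
Reagents that add atoms: N-bromosuccinimide, O=C1CCC(=O)N1Br
Why: Proposed new method: an enantiospecific bromonium-triggered semipinacol rearrangement with a 1,2-methyl shift inside an endocyclic tertiary cyclopentenol, in which Lewis-base-activated NBS delivers Br+ to the less hindered, hydrogen-bonding hydroxyl face to give 3, the carbinol methyl then lies antiperiplanar to the weaker tertiary C–Br bond and migrates with C=O formation as driving force (epoxide closure is impossible from the syn-hydroxyl ion and ring contraction to a cyclobutane is strained), so the carbinol configuration is relayed to the (R)-C–Br centre while the gem-dimethyl carbon is built; the closest known reaction type is the halonium-induced semipinacol rearrangement of allylic alcohols, established for aryl shifts and strain-releasing ring enlargements from exocyclic carbinols.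

Step 3
Reactants: 4 (3R)-3-bromo-2,2-dimethylcyclopentan-1-one
Product: 8 (2S,4R)-4-bromo-2-chloro-3,3-dimethylcyclohexan-1-one, via lithium dichloromethyl carbinolate 5 (not isolated), via dilithiated chlorocarbenoid 6 (not isolated), via lithium chloroenolate 7 (not isolated)
Conditions: CH2Cl2 (1.5 equiv), LDA (1.4 equiv), THF, −95 °C, then 4; LDA (1.5 equiv), −95 to −60 °C; AcOH, −78 °C; then HCl (cat.), CH2Cl2, 23 °C
Reagents that add atoms: dichloromethane, ClCCl
Why: Carbonyl addition of dichloromethyllithium is followed by a beta-oxido carbenoid one-carbon ring enlargement (a 1,2-shift to a carbenoid carbon), in which deprotonation of 5 gives 6, loss of LiCl is coupled to migration of the more substituted, electron-richer quaternary ring carbon so that the five-membered ring becomes six-membered with chlorine next to the gem-dimethyl carbon in 7, the cold quench comes before the enolate can displace the gamma-bromide, and acid-catalysed equilibration of the alpha-chloro centre settles on the axial chloride trans to the equatorial bromide (one Cl/Me gauche contact fewer and opposed C–Cl and C=O dipoles), which sets (2S).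

Step 4
Reactants: 8 (2S,4R)-4-bromo-2-chloro-3,3-dimethylcyclohexan-1-one
Product: 9 (1S,3S,5R)-5-bromo-3-chloro-4,4-dimethyl-2-oxocyclohexyl acetate
Conditions: PhI(OAc)2 (1.2 equiv), BF3·OEt2 (30 mol %), AcOH, 23 °C
Reagents that add atoms: (diacetoxyiodo)benzene, CC(=O)OI(OC(C)=O)c1ccccc1
Why: This is an alpha-acetoxylation of a ketone with a trivalent iodine reagent under acid-promoted enolisation, in which only the alpha-methylene should react because the CHCl position is flanked by the quaternary carbon and deactivated by chlorine, and the epimerisable new centre ends equatorial, cis to bromine and trans to the axial chlorine, because the other epimer would suffer a syn-diaxial Cl/OAc contact, which sets (1S).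

Step 5
Reactants: 9 (1S,3S,5R)-5-bromo-3-chloro-4,4-dimethyl-2-oxocyclohexyl acetate
Product: 10 (1S,3S,5R)-5-bromo-3-chloro-2-ethenyl-2-hydroxy-4,4-dimethylcyclohexyl acetate (either epimer at the carbinol carbon)
Conditions: CH2=CHMgBr (1.3 equiv), LaCl3·2LiCl (30 mol %), THF, −78 °C; AcOH, −78 °C
Reagents that add atoms: vinylmagnesium bromide, C=C[Mg]Br
Why: This is a lanthanide-assisted Grignard 1,2-addition to an alpha-chloro ketone (chlorohydrin formation), in which the ketone, activated by two alpha-heteroatoms, outcompetes the acetate at −78 °C, LaCl3·2LiCl suppresses enolisation, the cold acidic quench prevents epoxide closure and acetyl migration, and the configuration of the new carbinol centre is irrelevant because that carbon becomes sp2 in step 6.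

Step 6
Reactants: 10 (1S,3S,5R)-5-bromo-3-chloro-2-ethenyl-2-hydroxy-4,4-dimethylcyclohexyl acetate
Product: 11 (1S,2Z,3R,5R)-5-bromo-2-(2-bromoethylidene)-3-chloro-4,4-dimethylcyclohexyl acetate
Conditions: PBr3 (0.4 equiv), Et2O, −20 to 0 °C
Reagents that add atoms: phosphorus tribromide, BrP(Br)Br
Why: This is an SN2' bromination of a tertiary vinyl carbinol with allylic transposition (the linalool to geranyl bromide reaction type), in which bromide attacks the unhindered vinyl terminus of the phosphite ester and allylic 1,3-strain places CH2Br on the side of the CHCl carbon, whose in-plane substituent is hydrogen (chlorine axial), rather than on the side of the carbon bearing the equatorial acetate, which gives the (Z)-alkene and leaves the three ring stereocentres untouched (the CHCl descriptor changes from S to R only through a change in priorities).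

## Compound list
1 | 2-methylcyclopent-2-en-1-one | CC1=CCCC1=O | starting material
2 | (1S)-1,2-dimethylcyclopent-2-en-1-ol | C[C@]1(O)CCC=C1C | intermediate
3 | bromonium ion of 2, bromine bridging the former alkene carbons on the hydroxyl face, anti to the carbinol methyl (cation, not isolated) | C[C@]1(O)CC[C@H]2[Br+][C@@]12C | intermediate
4 | (3R)-3-bromo-2,2-dimethylcyclopentan-1-one | O=C1CC[C@@H](Br)C1(C)C | intermediate
5 | lithium (3R)-3-bromo-1-(dichloromethyl)-2,2-dimethylcyclopentan-1-olate, both carbinol epimers serve (not isolated) | [Li]OC1(C(Cl)Cl)CC[C@@H](Br)C1(C)C | intermediate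
6 | lithium (3R)-3-bromo-1-[dichloro(lithio)methyl]-2,2-dimethylcyclopentan-1-olate (not isolated) | [Li]OC1(C([Li])(Cl)Cl)CC[C@@H](Br)C1(C)C | intermediate
7 | lithium (4R)-4-bromo-2-chloro-3,3-dimethylcyclohex-1-en-1-olate (not isolated) | [Li]OC1=C(Cl)C(C)(C)[C@H](Br)CC1 | intermediate
8 | (2S,4R)-4-bromo-2-chloro-3,3-dimethylcyclohexan-1-one, Cl axial and trans to equatorial Br | O=C1CC[C@@H](Br)C(C)(C)[C@@H]1Cl | intermediate
9 | (1S,3S,5R)-5-bromo-3-chloro-4,4-dimethyl-2-oxocyclohexyl acetate, OAc cis to Br and trans to Cl | CC(=O)O[C@H]1C[C@@H](Br)C(C)(C)[C@H](Cl)C1=O | intermediate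
10 | (1S,3S,5R)-5-bromo-3-chloro-2-ethenyl-2-hydroxy-4,4-dimethylcyclohexyl acetate, carbinol centre unassigned because both epimers converge | CC(=O)O[C@H]1C[C@@H](Br)C(C)(C)[C@H](Cl)C1(O)C=C | intermediate
11 | (1S,2Z,3R,5R)-5-bromo-2-(2-bromoethylidene)-3-chloro-4,4-dimethylcyclohexyl acetate | CC(=O)O[C@H]1C[C@@H](Br)C(C)(C)[C@H](Cl)/C1=C\CBr | target

## Step count and risks
Total step count: 6. Longest linear sequence: 6 (fully linear from 1).

The three steps most likely to fail are steps 2, 3 and 4.

**Step 2 (the proposed new step).**
- Risks: proton loss from the bromonium ion to an allylic bromide, ionisation or dehydration of the tertiary allylic alcohol, and leakage through an open beta-bromo cation that would erode the chirality transfer.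
- Fallback (known chemistry only): set out from 1 and run the step 1 addition with the mirror-image ligand to get (1R)-1,2-dimethylcyclopent-2-en-1-ol F1. Epoxidise under hydroxyl direction (VO(acac)2, t-BuOOH, CH2Cl2) to (1R,2S,3S)-2,3-epoxy-1,2-dimethylcyclopentan-1-ol F2. Trigger the epoxy-alcohol semipinacol methyl shift with BF3·OEt2 at −78 °C to (3S)-3-hydroxy-2,2-dimethylcyclopentan-1-one F3. Replace the hydroxyl by bromide with inversion (CBr4, PPh3, toluene, 60 °C). The route is rejoined at 4.

**Step 3.**
- Risks: incomplete second deprotonation, fragmentation of alkoxide 5 with loss of bromide, cyclopropane formation from 7, or migration of the methylene instead of the quaternary carbon.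
- Fallback: this makes the C–Cl bond by electrophilic chlorination instead of carrying chlorine in the carbenoid. Set out from 4 and add dibromomethyllithium (CH2Br2, LDA, THF, −95 °C, AcOH quench) to get (3R)-3-bromo-1-(dibromomethyl)-2,2-dimethylcyclopentan-1-ol F4. Treat with n-BuLi (2.1 equiv, −95 °C). The fast bromine–lithium exchange of the geminal dibromide and the same type of 1,2-shift give the regiodefined lithium (4R)-4-bromo-3,3-dimethylcyclohex-1-en-1-olate F5. Trap it in the flask with TMSCl as [(4R)-4-bromo-3,3-dimethylcyclohex-1-en-1-yl]oxy-trimethylsilane F6. Chlorinate with NCS (CH2Cl2, 0 °C), then apply the same acid equilibration. The route is rejoined at 8.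

**Step 4.**
- Risks: sluggish enolisation of the chloro ketone, attack at the CHCl carbon, or double oxidation.
- Fallback (Rubottom sequence): set out from 8 and silylate under soft enolisation (TMSOTf, Et3N, CH2Cl2, 0 °C) to [(4R,6S)-4-bromo-6-chloro-5,5-dimethylcyclohex-1-en-1-yl]oxy-trimethylsilane F7. Oxidise with mCPBA (NaHCO3, CH2Cl2, 0 °C, citric acid work-up) on the face opposite the axial chlorine to (2S,4R,6S)-4-bromo-2-chloro-6-hydroxy-3,3-dimethylcyclohexan-1-one F8. Acetylate (Ac2O, pyridine, 0 °C). The route is rejoined at 9.

## Further compounds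
F1 | step 2 | (1R)-1,2-dimethylcyclopent-2-en-1-ol | C[C@@]1(O)CCC=C1C
F2 | step 2 | (1R,2S,3S)-2,3-epoxy-1,2-dimethylcyclopentan-1-ol (epoxide syn to OH) | C[C@@]1(O)CC[C@@H]2O[C@]12C
F3 | step 2 | (3S)-3-hydroxy-2,2-dimethylcyclopentan-1-one | O=C1CC[C@H](O)C1(C)C
F4 | step 3 | (3R)-3-bromo-1-(dibromomethyl)-2,2-dimethylcyclopentan-1-ol | OC1(C(Br)Br)CC[C@@H](Br)C1(C)C
F5 | step 3 | lithium (4R)-4-bromo-3,3-dimethylcyclohex-1-en-1-olate | [Li]OC1=CC(C)(C)[C@H](Br)CC1
F6 | step 3 | [(4R)-4-bromo-3,3-dimethylcyclohex-1-en-1-yl]oxy-trimethylsilane | C[Si](C)(C)OC1=CC(C)(C)[C@H](Br)CC1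
F7 | step 4 | [(4R,6S)-4-bromo-6-chloro-5,5-dimethylcyclohex-1-en-1-yl]oxy-trimethylsilane | C[Si](C)(C)OC1=CC[C@@H](Br)C(C)(C)[C@@H]1Cl
F8 | step 4 | (2S,4R,6S)-4-bromo-2-chloro-6-hydroxy-3,3-dimethylcyclohexan-1-one | O[C@H]1C[C@@H](Br)C(C)(C)[C@H](Cl)C1=O
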